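## Retrosynthetic overview

1. C15–O: the feruloyl ester is formed last from ferulic acid and labd-7-ene-2α,15-diol. C11–C12: Wittig union of 2-oxodrim-7-en-11-al with the C12–C15 ylide made from (S)-4-methyldihydrofuran-2(3H)-one, then diimide.
2. C9–C11 comes from methylenation of the C9 carbonyl and hydroboration (sets C9). The C4 gem-dimethyl group comes from the ene-derived C4 methylene by oxidation at C2, conjugation and Me2CuLi addition. C2 is set last as 2α by Li/NH3.
3. Key disconnection C2–C3 of ring A: intramolecular carbonyl-ene reaction of a keto aldehyde. It rests on the 1,3 relation in ring A between the C2 oxygen and C4 (the unit O–C2–C3–C4, the mark of an aldehyde ene reaction with a 2-propenyl group), next to ring B, a 2-methylcyclohexene that maps onto carvone with C5 and C10.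
4. Ring order: ring B is bought as (R)-carvone (C5); methylation and alkylation with tert-butyl bromoacetate at the α′ carbon set C10; ring A is closed second.

Key step: step 5

Assumption: (S)-4-methyldihydrofuran-2(3H)-one is taken as a commercial single enantiomer.

Assumption: the methylation product is used as its mixture of methyl epimers and the diol as its mixture of carbinol epimers, because these centres become planar again. The ene product and the trienol are drawn as the expected 2β epimers, and any 2α epimer is carried along, because C2 becomes planar in step 7 and is set in step 17.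

Labdane numbering is used for the bicyclic compounds throughout.

## Route

Step 1
Reactants: 1 (R)-carvone
Product: 3 (5R,6S)-2,6-dimethyl-5-(prop-1-en-2-yl)cyclohex-2-en-1-one (trans-6-methylcarvone), via lithium enolate 2 (not isolated)
Conditions: LiN(i-Pr)2, THF, −78 °C; MeI, −78 to 0 °C
Reagents that add atoms: iodomethane, CI
Why: Kinetic deprotonation at the α′ carbon gives the cross-conjugated enolate 2, whose methylation (enolate alkylation) should occur mainly anti to the 2-propenyl group; the new centre becomes planar again in step 2, so both epimers are used.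

Step 2
Reactants: 3 trans-6-methylcarvone; 4 tert-butyl bromoacetate
Product: 6 tert-butyl 2-[(1S,6S)-1,3-dimethyl-2-oxo-6-(prop-1-en-2-yl)cyclohex-3-en-1-yl]acetate, via lithium enolate 5 (not isolated)
Conditions: LiN(i-Pr)2, THF, −78 to 0 °C; DMPU, 4, −78 to −20 °C
Reagents that add atoms: none
Why: Enolate alkylation of the tetrasubstituted enolate 5 should take place on the face anti to the neighbouring 2-propenyl group, so that the acetate arm ends trans to it and the methyl cis, which sets the quaternary centre C10 as is known for second alkylations of 6-alkylcarvones.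

Step 3
Reactants: 6 keto ester
Product: 7 2-[(1S,6S)-2-hydroxy-1,3-dimethyl-6-(prop-1-en-2-yl)cyclohex-3-en-1-yl]ethan-1-ol (carbinol epimers)
Conditions: LiAlH4, Et2O, 0 °C
Reagents that add atoms: none
Why: Hydride reduction takes the tert-butyl ester to the primary alcohol and the enone carbonyl to the allylic alcohol (1,2-reduction); the carbinol epimers do not matter because this carbon is reoxidised in step 4.

Step 4
Reactants: 7 diol
Product: 8 2-[(1S,6S)-1,3-dimethyl-2-oxo-6-(prop-1-en-2-yl)cyclohex-3-en-1-yl]acetaldehyde
Conditions: (COCl)2, DMSO, CH2Cl2, −78 °C; Et3N, −78 to 0 °C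
Reagents that add atoms: none
Why: Swern oxidation activates both hydroxyl groups as alkoxysulfonium ions before the base is added, so the 1,4-diol should give the keto aldehyde without passing through a lactol that could be oxidised on to a lactone.

Step 5
Reactants: 8 keto aldehyde
Product: 9 (4aS,7R,8aS)-7-hydroxy-2,8a-dimethyl-5-methylidene-4a,5,6,7,8,8a-hexahydronaphthalen-1(4H)-one (2β-hydroxy-4-methylene enone)
Conditions: Me2AlCl (2.5 equiv), CH2Cl2, −78 to 0 °C; 1 M HCl work-up
Reagents that add atoms: none
Why: Me2AlCl activates the aldehyde, whose carbon C2 is attacked by the terminal carbon C3 of the 2-propenyl group while a hydrogen of the allylic methyl passes to oxygen through a six-membered ene transition state (Lewis-acid-promoted type 2 carbonyl-ene cyclization, the known route from 5-methylhex-5-enals to 3-methylenecyclohexanols). Ring A closes as a six-membered ring, exo with respect to the C=O and with both alkene carbons C3 and C4 inside the new ring, fused trans to ring B because the arm on C10 and the 2-propenyl group on C5 are trans and both equatorial on the carvone ring. In the chair transition state the oxygen has to be axial to reach the methyl hydrogen, which here is the β face, cis to the axial C10 methyl, so the 2β carbinol is expected as the main epimer, and the syn-axial methyl may let some 2α epimer form through a boat-like transition state. The step needs chemoselectivity for the aldehyde over the hindered enone carbonyl and hydrogen transfer from the methyl group instead of proton loss into the ring; the 1,1-disubstituted alkene held next to the aldehyde and the proton-scavenging, methane-releasing aluminium reagent should secure both. The C2 configuration is not needed later, because C2 is oxidised in step 7 and set as 2α in step 17, and a ring-alkene isomer or a C4 chloride from a stepwise Prins course would also be carried to enone 12 by steps 6 and 7.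

Step 6
Reactants: 9 hydroxy enone
Product: 10 (2R,4aS,8aS)-7,8a-dimethyl-4,8-dimethylidene-1,2,3,4,4a,5,8,8a-octahydronaphthalen-2-ol
Conditions: Ph3PCH3Br, KOt-Bu, toluene, 90 °C
Reagents that add atoms: methyltriphenylphosphonium bromide, C[P+](c1ccccc1)(c1ccccc1)c1ccccc1.[Br-]
Why: Wittig methylenation with excess Ph3P=CH2 under forcing conditions should convert the hindered C9 enone carbonyl, which has no epimerisable α centre, into the exocyclic methylene of a transoid diene, the free hydroxyl being carried as its alkoxide.

Step 7
Reactants: 10 trienol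
Product: 12 (4aS,8aS)-4,7,8a-trimethyl-8-methylidene-4a,5,8,8a-tetrahydronaphthalen-2(1H)-one, via β,γ-unsaturated ketone 11 (not isolated)
Conditions: Dess–Martin periodinane, NaHCO3, CH2Cl2, 0 °C to rt; then DBU, CH2Cl2, rt
Reagents that add atoms: none
Why: Dess–Martin oxidation of the homoallylic alcohol gives ketone 11, and base-catalysed isomerisation through the dienolate (deprotonation at the doubly activated C3, protonation at the exocyclic carbon) should move the double bond into conjugation as the C3–C4 enone; C2 becomes planar, so both C2 epimers of 10 converge here.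

Step 8
Reactants: 12 enone
Product: 14 (4aS,8aS)-4,4,7,8a-tetramethyl-8-methylidene-3,4,4a,5,8,8a-hexahydronaphthalen-2(1H)-one (drima-7,9(11)-dien-2-one), via trimethylsilyl enol ether 13 (not isolated)
Conditions: Me2CuLi (from MeLi and CuI), Me3SiCl, THF, −78 to −20 °C; then K2CO3 (cat.), MeOH, 0 °C
Reagents that add atoms: lithium dimethylcuprate, [Li+].C[Cu-]C
Why: Cuprate conjugate addition to the β-methyl enone, accelerated by Me3SiCl, should create the C4 gem-dimethyl group as in the classical copper-mediated methylation of isophorone to 3,3,5,5-tetramethylcyclohexanone; the two methyl groups on C4 are alike, so no stereocentre arises, the diene is inert, and methanolysis cleaves enol ether 13.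

Step 9
Reactants: 14 dienone
Product: 16 drim-7-ene-2β,11-diol, via bis(9-BBN) adduct 15 (not isolated)
Conditions: 9-BBN (3 equiv), THF, 0 to 65 °C; then NaOH, H2O2, 0 °C to rt
Reagents that add atoms: hydrogen peroxide, OO
Why: Hydroboration–oxidation: 9-BBN should add boron to the terminal carbon C11 of the exocyclic alkene and deliver hydrogen to C9 from the α face, opposite to the axial methyl on the neighbouring C10, which sets H-9 α and the hydroxymethyl group β, while the trisubstituted C7–C8 alkene is left; the excess borane also reduces the C2 ketone from the open α face to the 2β carbinol, which is reoxidised in step 10.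

Step 10
Reactants: 16 diol
Product: 17 2-oxodrim-7-en-11-al
Conditions: Dess–Martin periodinane (3 equiv), NaHCO3, CH2Cl2, 0 °C to rt
Reagents that add atoms: none
Why: Dess–Martin oxidation under bicarbonate buffer converts both alcohols in one operation and, being neutral, should leave the epimerisable C9 centre of the β,γ-unsaturated aldehyde untouched.

Step 11
Reactants: 18 (S)-4-methyldihydrofuran-2(3H)-one
Product: 19 ethyl (S)-4-iodo-3-methylbutanoate
Conditions: Me3SiI, EtOH, CH2Cl2, 0 °C to rt
Reagents that add atoms: iodotrimethylsilane, C[Si](C)(C)I; ethanol, CCO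
Why: Iodide opens the activated lactone by SN2 attack at the O–CH2 carbon and the acid is esterified by the ethanol and HI present (Fischer esterification), a known route from lactones to ω-iodo esters; the stereocentre is one carbon away from the reacting carbon and is not touched.

Step 12
Reactants: 19 iodo ester
Product: 20 (S)-4-iodo-3-methylbutan-1-ol
Conditions: i-Bu2AlH, CH2Cl2, −78 to −20 °C
Reagents that add atoms: none
Why: Hydride reduction of the ester with i-Bu2AlH at low temperature should give the primary alcohol and leave the primary iodide.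

Step 13
Reactants: 20 iodo alcohol
Product: 21 benzyl (S)-4-iodo-3-methylbutyl ether
Conditions: BnOC(=NH)CCl3, TfOH (cat.), CH2Cl2/cyclohexane, 0 °C to rt
Reagents that add atoms: benzyl 2,2,2-trichloroacetimidate, ClC(Cl)(Cl)C(=N)OCc1ccccc1
Why: Acid-catalysed benzylation with the trichloroacetimidate avoids an alkoxide, which would close the iodo alcohol to 3-methyltetrahydrofuran.

Step 14
Reactants: 21 iodo benzyl ether
Product: 22 [(2S)-4-(benzyloxy)-2-methylbutyl]triphenylphosphonium iodide
Conditions: PPh3, MeCN, reflux
Reagents that add atoms: triphenylphosphine, c1ccc(cc1)P(c1ccccc1)c1ccccc1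
Why: SN2 quaternisation of triphenylphosphine by the primary iodide gives the phosphonium salt; the β branch slows the reaction but should not prevent it at reflux.

Step 15
Reactants: 17 2-oxodrim-7-en-11-al; 22 phosphonium iodide
Product: 24 (11Z)-15-(benzyloxy)labda-7,11-dien-2-one, via phosphorus ylide 23 (not isolated)
Conditions: 22, NaN(SiMe3)2, THF, −78 to 0 °C; then 17, −78 °C to rt
Reagents that add atoms: none
Why: Wittig olefination: the non-stabilised ylide 23 should add to the aldehyde at low temperature faster than it deprotonates C9 or attacks the hindered C2 ketone, as in Wittig reactions of α-cyclocitral, giving mainly the (Z)-C11–C12 alkene, whose geometry is irrelevant because it is saturated in step 16.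

Step 16
Reactants: 24 dienone
Product: 25 (13R)-15-(benzyloxy)labd-7-en-2-one
Conditions: KO2CN=NCO2K, AcOH, MeOH/CH2Cl2, rt
Reagents that add atoms: none
Why: Diimide reduction transfers hydrogen in a concerted syn manner to the 1,2-disubstituted alkene much faster than to the trisubstituted C7–C8 alkene and leaves the ketone and the benzyl ether; this hydrazide-free diimide source avoids hydrazone formation at C2.

Step 17
Reactants: 25 keto benzyl ether
Product: 26 (13R)-labd-7-ene-2α,15-diol
Conditions: Li, NH3 (l), THF, t-BuOH, −78 to −40 °C; NH4Cl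
Reagents that add atoms: none
Why: Dissolving metal reduction should give the thermodynamically preferred equatorial alcohol of the hindered cyclohexanone, here the 2α carbinol (the axial 2β epimer would be syn-axial to the methyl groups on C4 and C10), and the same conditions cleave the benzyl ether by electron transfer to the arene; the isolated trisubstituted alkene is inert.

Step 18
Reactants: 26 diol; 27 ferulic acid
Product: 28 (13R)-2α-hydroxylabd-7-en-15-yl (E)-3-(4-hydroxy-3-methoxyphenyl)prop-2-enoate (CNP0175017.1)
Conditions: PPh3, i-PrO2CN=NCO2i-Pr, THF, 0 °C to rt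
Reagents that add atoms: none
Why: Mitsunobu esterification should activate the unhindered primary C15 hydroxyl and not the secondary C2 hydroxyl flanked by two neopentyl-type carbons, and the carboxylic acid of ferulic acid, far more acidic than its phenol, is the nucleophile, so the ester forms without protecting groups; C15 is not a stereocentre and the (E) alkene comes unchanged from ferulic acid.

## Compound list

1 | (R)-carvone, (5R)-2-methyl-5-(prop-1-en-2-yl)cyclohex-2-en-1-one | CC1=CC[C@H](CC1=O)C(C)=C | starting material
2 | lithium enolate of 1 (cross-conjugated dienolate) | CC1=CC[C@H](C=C1O[Li])C(C)=C | intermediate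
3 | (5R,6S)-2,6-dimethyl-5-(prop-1-en-2-yl)cyclohex-2-en-1-one (trans-6-methylcarvone, main epimer; 6R epimer carried along) | CC1=CC[C@H]([C@H](C)C1=O)C(C)=C | intermediate
4 | tert-butyl bromoacetate | CC(C)(C)OC(=O)CBr | starting material
5 | lithium enolate of 3 | CC1=CC[C@H](C(C)=C1O[Li])C(C)=C | intermediate
6 | tert-butyl 2-[(1S,6S)-1,3-dimethyl-2-oxo-6-(prop-1-en-2-yl)cyclohex-3-en-1-yl]acetate (arm trans to 2-propenyl) | CC(C)(C)OC(=O)C[C@]1(C)C(=O)C(C)=CC[C@H]1C(C)=C | intermediate
7 | 2-[(1S,6S)-2-hydroxy-1,3-dimethyl-6-(prop-1-en-2-yl)cyclohex-3-en-1-yl]ethan-1-ol (both epimers at the ring carbinol, centre left undefined) | OCC[C@]1(C)C(O)C(C)=CC[C@H]1C(C)=C | intermediate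
8 | 2-[(1S,6S)-1,3-dimethyl-2-oxo-6-(prop-1-en-2-yl)cyclohex-3-en-1-yl]acetaldehyde | O=CC[C@]1(C)C(=O)C(C)=CC[C@H]1C(C)=C | intermediate
9 | (4aS,7R,8aS)-7-hydroxy-2,8a-dimethyl-5-methylidene-4a,5,6,7,8,8a-hexahydronaphthalen-1(4H)-one (trans-fused, 2β-OH axial and cis to the C10 methyl; expected main epimer) | O=C1C(C)=CC[C@H]2C(=C)C[C@@H](O)C[C@]12C | intermediate
10 | (2R,4aS,8aS)-7,8a-dimethyl-4,8-dimethylidene-1,2,3,4,4a,5,8,8a-octahydronaphthalen-2-ol | C=C1C(C)=CC[C@H]2C(=C)C[C@@H](O)C[C@]12C | intermediate
11 | (4aS,8aS)-7,8a-dimethyl-4,8-dimethylidene-3,4,4a,5,8,8a-hexahydronaphthalen-2(1H)-one | C=C1C(C)=CC[C@H]2C(=C)CC(=O)C[C@]12C | intermediate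
12 | (4aS,8aS)-4,7,8a-trimethyl-8-methylidene-4a,5,8,8a-tetrahydronaphthalen-2(1H)-one | C=C1C(C)=CC[C@H]2C(C)=CC(=O)C[C@]12C | intermediate
13 | trimethylsilyl enol ether of 14 (C2–C3 enol ether) | C=C1C(C)=CC[C@H]2C(C)(C)C=C(O[Si](C)(C)C)C[C@]12C | intermediate
14 | drima-7,9(11)-dien-2-one | C=C1C(C)=CC[C@H]2C(C)(C)CC(=O)C[C@]12C | intermediate
15 | bis(9-BBN) adduct (C11 alkylborane and C2 borinate, H-9 α, 2β-O) | C(B5C6CCCC5CCC6)[C@H]1C(C)=CC[C@H]2C(C)(C)C[C@@H](OB3C4CCCC3CCC4)C[C@]12C | intermediate
16 | drim-7-ene-2β,11-diol | OC[C@H]1C(C)=CC[C@H]2C(C)(C)C[C@@H](O)C[C@]12C | intermediate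
17 | 2-oxodrim-7-en-11-al | O=C[C@H]1C(C)=CC[C@H]2C(C)(C)CC(=O)C[C@]12C | intermediate
18 | (S)-4-methyldihydrofuran-2(3H)-one | O=C1C[C@H](C)CO1 | starting material
19 | ethyl (S)-4-iodo-3-methylbutanoate | CCOC(=O)C[C@H](C)CI | intermediate
20 | (S)-4-iodo-3-methylbutan-1-ol | OCC[C@H](C)CI | intermediate
21 | benzyl (S)-4-iodo-3-methylbutyl ether | O(Cc1ccccc1)CC[C@H](C)CI | intermediate
22 | [(2S)-4-(benzyloxy)-2-methylbutyl]triphenylphosphonium iodide | O(Cc1ccccc1)CC[C@H](C)C[P+](c1ccccc1)(c1ccccc1)c1ccccc1.[I-] | intermediate
23 | [(2S)-4-(benzyloxy)-2-methylbutylidene]triphenylphosphorane | O(Cc1ccccc1)CC[C@H](C)C=P(c1ccccc1)(c1ccccc1)c1ccccc1 | intermediate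
24 | (11Z)-15-(benzyloxy)labda-7,11-dien-2-one (C13 as in 22) | O(Cc1ccccc1)CC[C@H](C)/C=C\[C@H]1C(C)=CC[C@H]2C(C)(C)CC(=O)C[C@]12C | intermediate
25 | (13R)-15-(benzyloxy)labd-7-en-2-one | O(Cc1ccccc1)CC[C@H](C)CC[C@H]1C(C)=CC[C@H]2C(C)(C)CC(=O)C[C@]12C | intermediate
26 | (13R)-labd-7-ene-2α,15-diol | OCC[C@H](C)CC[C@H]1C(C)=CC[C@H]2C(C)(C)C[C@H](O)C[C@]12C | intermediate
27 | ferulic acid | COc1cc(/C=C/C(=O)O)ccc1O | starting material
28 | (13R)-2α-hydroxylabd-7-en-15-yl (E)-ferulate, CNP0175017.1 | COc1cc(/C=C/C(=O)OCC[C@H](C)CC[C@H]2C(C)=CC[C@H]3C(C)(C)C[C@H](O)C[C@]23C)ccc1O | target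

## Step count and risks

Total: 18 steps. Longest linear sequence: 14 steps (steps 1–10 and 15–18); steps 11–14 make the side-chain fragment.

Steps most likely to fail:

1. Step 5 (carbonyl-ene closure). The C2–C3 bond may form without the concerted hydrogen transfer (a stepwise Prins course with chloride capture or proton loss into the ring), a methyl group may pass from aluminium to the aldehyde, or closure may be slow because the axial oxygen demanded by the chair transition state clashes with the C10 methyl. Fallback, from 6 back to 9: the same bond can be made by an intramolecular Nozaki–Hiyama allylation. Ene-type allylic chlorination of the 2-propenyl group of keto ester 6 with hypochlorous acid (Ca(OCl)2, CO2, CH2Cl2/H2O) would give the allylic chloride F1. Reduction with i-Bu2AlH would give the chloro diol F2, and Swern oxidation the chloro keto aldehyde F3. CrCl2 in THF would then turn the allylic chloride into a nucleophile that adds to the aldehyde and not to the ketone, closing ring A to the 2-hydroxy-4-methylene enone 9 (either C2 epimer serves).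

2. Step 15 (Wittig olefination). The basic ylide may deprotonate the aldehyde at C9, which would epimerise C9 or move the C7–C8 double bond into conjugation, and addition to the hindered aldehyde may be slow. Fallback, from 16 back to 25: the roles are reversed so that the decalin partner carries no acidic hydrogen next to a carbonyl. Mitsunobu thioetherification of the primary hydroxyl of diol 16 with 1-phenyl-1H-tetrazole-5-thiol would give the sulfide F4, and H2O2 with (NH4)6Mo7O24 the sulfone F5. Iodide 21 would be oxidised with trimethylamine N-oxide in DMSO (Kornblum-type oxidation) to (S)-4-(benzyloxy)-2-methylbutanal F6. Julia–Kocienski olefination of F5 with F6 (KN(SiMe3)2, two equivalents because of the free 2β hydroxyl, −78 °C) would give the (E)-alkene F7. Diimide reduction would give the saturated 2β alcohol F8, and Dess–Martin oxidation would return to ketone 25.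

3. Step 6 (methylenation of the C9 carbonyl). Enolisation toward C6 and slow addition of the ylide to a carbonyl flanked by the quaternary C10 and the substituted C8 may leave starting material. Fallback, from 9 back to 10: Peterson olefination. Me3SiCH2Li with CeCl3 (THF, −78 to 0 °C) adds to the C9 carbonyl to give the β-hydroxysilane F9, and KH in THF induces syn elimination to trienol 10.

## Further compounds

F1 | step 5 | 3-chloroprop-1-en-2-yl analogue of keto ester 6 | CC(C)(C)OC(=O)C[C@]1(C)C(=O)C(C)=CC[C@H]1C(CCl)=C
F2 | step 5 | 3-chloroprop-1-en-2-yl analogue of diol 7 (carbinol epimers) | OCC[C@]1(C)C(O)C(C)=CC[C@H]1C(CCl)=C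
F3 | step 5 | 3-chloroprop-1-en-2-yl analogue of keto aldehyde 8 | O=CC[C@]1(C)C(=O)C(C)=CC[C@H]1C(CCl)=C
F4 | step 15 | 11-[(1-phenyl-1H-tetrazol-5-yl)sulfanyl]drim-7-en-2β-ol | c1ccccc1-n1nnnc1SC[C@H]1C(C)=CC[C@H]2C(C)(C)C[C@@H](O)C[C@]12C
F5 | step 15 | 11-[(1-phenyl-1H-tetrazol-5-yl)sulfonyl]drim-7-en-2β-ol | c1ccccc1-n1nnnc1S(=O)(=O)C[C@H]1C(C)=CC[C@H]2C(C)(C)C[C@@H](O)C[C@]12C
F6 | step 15 | (S)-4-(benzyloxy)-2-methylbutanal | O(Cc1ccccc1)CC[C@H](C)C=O
F7 | step 15 | (11E)-15-(benzyloxy)labda-7,11-dien-2β-ol | O(Cc1ccccc1)CC[C@H](C)/C=C/[C@H]1C(C)=CC[C@H]2C(C)(C)C[C@@H](O)C[C@]12C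
F8 | step 15 | (13R)-15-(benzyloxy)labd-7-en-2β-ol | O(Cc1ccccc1)CC[C@H](C)CC[C@H]1C(C)=CC[C@H]2C(C)(C)C[C@@H](O)C[C@]12C
F9 | step 6 | adduct of 9 with a hydroxyl and a (trimethylsilyl)methyl group on C9 (C9 configuration not relevant, left undefined) | C[Si](C)(C)CC1(O)C(C)=CC[C@H]2C(=C)C[C@@H](O)C[C@]12C
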